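**Plan**
1. Ring C is cut first: O1–C2 and C2–C3 (C2 is one carbon from DMF dimethyl acetal), then C3–C4 between a ring B benzylic zinc reagent and a protected ring A aldehyde.
2. Ring B is cut at C2'–C3' and C6'–C1'. Its run O3'/O4'/O5'/prenyl on C3'–C6' is a 2-prenyl-3,4-dimethoxyfuran (ring oxygen = O3'); C1'/C2' with the future C3 carbon and the second prenyl group are a 4-prenylated ynoate.
3. Forward: the furan is made from diglycolate and oxalate and then prenylated; the ynoate comes from methyl propiolate; cycloaddition with bridge opening gives the hexasubstituted ring B, and the new phenol steers removal of the O4' methyl group.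
4. The ester carbon becomes C3: ester → benzylic chloride → zinc reagent → addition to the ring A aldehyde → deoxybenzoin → enaminone → ring C closure together with removal of all MOM groups.
5. Stereochemistry: the target has no stereocentre and no stereogenic double bond; the centres of 12 and 22 and the enamine geometry of 24 are transient.

Key step: step 7

Assumption: benzoates and benzyl derivatives are numbered so that their ring locants coincide with the primed ring B locants of the target (prenyl = 3-methylbut-2-en-1-yl, at C2 and C6; MOM = methoxymethyl).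

**Step 1**
Reactants: 1 dimethyl diglycolate; 2 dimethyl oxalate
Product: 3 dimethyl 3,4-dihydroxyfuran-2,5-dicarboxylate
Conditions: NaOMe, MeOH, reflux; then aq. HCl
Reagents that add atoms: none
Why: A double Claisen (Hinsberg-type) condensation of the two activated methylene groups of 1 with both carbonyls of 2 closes the five-membered ring, and enolisation aromatises it, the classical entry to 3,4-dihydroxyfuran-2,5-dicarboxylates.

**Step 2**
Reactants: 3 dimethyl 3,4-dihydroxyfuran-2,5-dicarboxylate
Product: 4 dimethyl 3,4-dimethoxyfuran-2,5-dicarboxylate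
Conditions: Me2SO4, K2CO3, acetone, reflux
Reagents that add atoms: dimethyl sulfate, COS(=O)(=O)OC
Why: The acidic enolic hydroxyls flanked by esters are O-methylated in a Williamson-type alkylation under carbonate.

**Step 3**
Reactants: 4 dimethyl 3,4-dimethoxyfuran-2,5-dicarboxylate
Product: 5 3,4-dimethoxyfuran-2,5-dicarboxylic acid
Conditions: NaOH, H2O/MeOH, reflux; then aq. HCl, 0 °C
Reagents that add atoms: sodium hydroxide, [Na+].[OH-]
Why: Ordinary saponification of two furoate esters, to which the enol ether groups are inert.

**Step 4**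
Reactants: 5 3,4-dimethoxyfuran-2,5-dicarboxylic acid
Product: 6 3,4-dimethoxyfuran
Conditions: Cu powder, quinoline, 200–220 °C, product distilled out
Reagents that add atoms: none
Why: Copper-mediated protodecarboxylation of furan-2-carboxylic acids in quinoline is the established preparation of this furan, and distillation removes the sensitive product from the hot medium.

**Step 5**
Reactants: 6 3,4-dimethoxyfuran; 7 prenyl bromide (1-bromo-3-methylbut-2-ene)
Product: 9 3,4-dimethoxy-2-(3-methylbut-2-en-1-yl)furan, via 2-lithio-3,4-dimethoxyfuran 8 (not isolated)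
Conditions: n-BuLi, THF, −78 → 0 °C; then 7, −78 °C → rt
Reagents that add atoms: none
Why: Alpha-lithiation of the symmetric furan (one possible site, acidified by the ring oxygen and the neighbouring methoxy group) followed by SN2 alkylation with an allylic bromide is the classical route to 2-prenylfurans.

**Step 6**
Reactants: 10 methyl propiolate; 7 prenyl bromide
Product: 11 methyl 6-methylhept-5-en-2-ynoate
Conditions: CuI (10 mol %), Bu4NBr (10 mol %), K2CO3, DMF, 23 °C
Reagents that add atoms: none
Why: Copper-acetylide allylation of a terminal alkyne under carbonate and phase-transfer conditions (Jeffery-type coupling) should give the skipped enyne mainly by attack at the primary carbon of the prenyl halide, the weak base leaving the isomerisable propargylic CH2 untouched.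

**Step 7**
Reactants: 9 3,4-dimethoxy-2-(3-methylbut-2-en-1-yl)furan; 11 methyl 6-methylhept-5-en-2-ynoate
Product: 13 methyl 3-hydroxy-4,5-dimethoxy-2,6-diprenylbenzoate, via oxanorbornadiene adduct 12 (not isolated)
Conditions: ZnI2 (20 mol %), 1,2-dichloroethane (2 M), 60 °C, sealed tube, Ar
Reagents that add atoms: none
Why: The furan, whose HOMO is raised by two methoxy groups and the alkyl group, should add across its 2,5-positions to the ZnI2-coordinated ynoate in a concerted but asynchronous normal-demand [4+2] cycloaddition that forms C2'–C3' and C6'–C1' and closes the six-membered carbocycle of ring B as 7-oxanorbornadiene 12. ZnI2 then assists heterolysis of the bridging C6'–O bond, the only one that gives a cation that is tertiary and delocalised onto the O4' methoxy group (a vinylogous oxocarbenium ion), and loss of the C3' proton aromatises the ring so that the furan oxygen ends as the free O3' hydroxyl. The closest known reactions are the Diels–Alder additions of 3,4-dialkoxyfurans and alkylfurans to acetylenic esters and the acid-induced isomerisation of the resulting oxanorbornadienes to phenols. The two bridgehead centres of 12 are transient and vanish on aromatisation, so no stereocentre has to be controlled. One regiochemistry is needed: the unsubstituted furan carbon (largest HOMO coefficient, least hindered) must bond to the ynoate beta carbon (largest LUMO coefficient), which both the polarisation by the ester and the donor prenyl group on the other furan terminus favour. A mild Lewis acid and moderate heat are chosen so that the reaction stays a cycloaddition and is not diverted to conjugate substitution at the free furan carbon or to protonation of the prenyl groups.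

**Step 8**
Reactants: 13 methyl 3-hydroxy-4,5-dimethoxy-2,6-diprenylbenzoate
Product: 14 methyl 3,4-dihydroxy-5-methoxy-2,6-diprenylbenzoate
Conditions: AlCl3 (1.3 equiv), pyridine (5 equiv), CH2Cl2, 40 °C; cold dilute HCl work-up
Reagents that add atoms: none
Why: In this chelation-assisted demethylation of a guaiacol unit, the aluminium phenoxide formed at O3' binds the neighbouring O4' methyl ether in a five-membered chelate and chloride removes that methyl group, while the aluminium catecholate so formed no longer activates the O5' ether and pyridine buffers the medium against protonation of the prenyl groups.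

**Step 9**
Reactants: 14 methyl 3,4-dihydroxy-5-methoxy-2,6-diprenylbenzoate
Product: 15 methyl 5-methoxy-3,4-bis(methoxymethoxy)-2,6-diprenylbenzoate
Conditions: MOMCl, i-Pr2NEt, Bu4NI (cat.), CH2Cl2, 0 → 40 °C, Ar
Reagents that add atoms: chloromethyl methyl ether, COCCl
Why: Standard base-mediated O-alkylation of both phenols gives acetal ethers that withstand hydride, organozinc and amide acetal reagents and can be removed together with those of ring A at the end.

**Step 10**
Reactants: 15 methyl 5-methoxy-3,4-bis(methoxymethoxy)-2,6-diprenylbenzoate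
Product: 16 [5-methoxy-3,4-bis(methoxymethoxy)-2,6-diprenylphenyl]methanol
Conditions: LiAlH4, THF, 0 °C → reflux; Fieser work-up
Reagents that add atoms: none
Why: LiAlH4 reduces even di-ortho-substituted benzoates to benzylic alcohols and leaves MOM ethers and isolated trisubstituted alkenes untouched.

**Step 11**
Reactants: 16 [5-methoxy-3,4-bis(methoxymethoxy)-2,6-diprenylphenyl]methanol
Product: 18 2-(chloromethyl)-4-methoxy-5,6-bis(methoxymethoxy)-1,3-diprenylbenzene (the benzylic chloride of 16), via benzylic mesylate 17 (not isolated)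
Conditions: MsCl, 2,4,6-collidine, LiCl, DMF, 0 °C
Reagents that add atoms: lithium chloride, [Li+].[Cl-]
Why: Collington–Meyers conditions convert the alcohol through its mesylate into the chloride by SN2 displacement in a buffered medium, avoiding free acid that would endanger the MOM ethers and prenyl groups.

**Step 12**
Reactants: 19 2,4,6-trihydroxybenzaldehyde
Product: 20 2,4,6-tris(methoxymethoxy)benzaldehyde
Conditions: NaH, MOMCl, DMF, 0 °C → rt
Reagents that add atoms: chloromethyl methyl ether, COCCl
Why: Exhaustive alkylation of the phenoxides with the hard electrophile MOMCl is O-selective and gives the known fully protected, non-enolisable ring A aldehyde.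

**Step 13**
Reactants: 18 benzylic chloride of ring B; 20 2,4,6-tris(methoxymethoxy)benzaldehyde
Product: 22 2-[5-methoxy-3,4-bis(methoxymethoxy)-2,6-diprenylphenyl]-1-[2,4,6-tris(methoxymethoxy)phenyl]ethan-1-ol (racemic), via benzylic zinc chloride 21 (not isolated)
Conditions: Zn dust, LiCl, THF, 25 °C; then 20, MgCl2, 25 °C; aq. NH4Cl
Reagents that add atoms: none
Why: LiCl-promoted zinc insertion into benzylic chlorides gives benzylic zinc reagents with little Wurtz coupling, and their MgCl2-accelerated 1,2-addition to the aldehyde forms the C3–C4 bond, the new carbinol centre being racemic and removed in the next step.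

**Step 14**
Reactants: 22 the carbinol from step 13
Product: 23 2-[5-methoxy-3,4-bis(methoxymethoxy)-2,6-diprenylphenyl]-1-[2,4,6-tris(methoxymethoxy)phenyl]ethan-1-one
Conditions: Dess–Martin periodinane, NaHCO3, CH2Cl2, 0 °C → rt
Reagents that add atoms: none
Why: Buffered Dess–Martin oxidation of a secondary benzylic alcohol to the ketone is neutral and does not touch alkenes, acetals or the electron-rich rings.

**Step 15**
Reactants: 23 the deoxybenzoin from step 14
Product: 24 (E)-3-(dimethylamino)-2-[5-methoxy-3,4-bis(methoxymethoxy)-2,6-diprenylphenyl]-1-[2,4,6-tris(methoxymethoxy)phenyl]prop-2-en-1-one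
Conditions: Me2NCH(OMe)2 (neat), 100 °C
Reagents that add atoms: N,N-dimethylformamide dimethyl acetal, COC(OC)N(C)C
Why: Condensation of the activated methylene of a deoxybenzoin with DMF dimethyl acetal is the standard way to introduce C2 in isoflavone synthesis, and the small electrophile should cope with the hindered benzylic position (the geometry of this push–pull alkene is not fixed and has no consequence).

**Step 16**
Reactants: 24 the enaminone from step 15
Product: 25 erythbigenin
Conditions: 3 M aq. HCl, MeOH/THF, 50 °C, Ar
Reagents that add atoms: none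
Why: Acidic methanolysis, routinely used for MOM ethers of prenylated polyphenols, should remove all five acetals, whereupon one freed ortho hydroxyl of ring A adds to the enaminone beta carbon and expels dimethylamine (addition–elimination, six-membered ring C closes through O1–C2), leaving the other ortho hydroxyl as the chelated 5-OH.

**Compound list**
1 | dimethyl diglycolate | COC(=O)COCC(=O)OC | starting material
2 | dimethyl oxalate | COC(=O)C(=O)OC | starting material
3 | dimethyl 3,4-dihydroxyfuran-2,5-dicarboxylate | COC(=O)c1oc(C(=O)OC)c(O)c1O | intermediate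
4 | dimethyl 3,4-dimethoxyfuran-2,5-dicarboxylate | COC(=O)c1oc(C(=O)OC)c(OC)c1OC | intermediate
5 | 3,4-dimethoxyfuran-2,5-dicarboxylic acid | OC(=O)c1oc(C(=O)O)c(OC)c1OC | intermediate
6 | 3,4-dimethoxyfuran | COc1cocc1OC | intermediate
7 | prenyl bromide (1-bromo-3-methylbut-2-ene) | CC(C)=CCBr | starting material
8 | 2-lithio-3,4-dimethoxyfuran | COc1coc([Li])c1OC | intermediate (not isolated)
9 | 3,4-dimethoxy-2-(3-methylbut-2-en-1-yl)furan | COc1coc(CC=C(C)C)c1OC | intermediate
10 | methyl propiolate | C#CC(=O)OC | starting material
11 | methyl 6-methylhept-5-en-2-ynoate | COC(=O)C#CCC=C(C)C | intermediate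
12 | methyl 5,6-dimethoxy-1,3-bis(3-methylbut-2-en-1-yl)-7-oxabicyclo[2.2.1]hepta-2,5-diene-2-carboxylate (racemic, one enantiomer drawn; bridgeheads fixed by the oxygen bridge) | COC(=O)C1=C(CC=C(C)C)[C@H]2O[C@]1(CC=C(C)C)C(OC)=C2OC | intermediate (not isolated)
13 | methyl 3-hydroxy-4,5-dimethoxy-2,6-bis(3-methylbut-2-en-1-yl)benzoate | COC(=O)c1c(CC=C(C)C)c(O)c(OC)c(OC)c1CC=C(C)C | intermediate
14 | methyl 3,4-dihydroxy-5-methoxy-2,6-bis(3-methylbut-2-en-1-yl)benzoate | COC(=O)c1c(CC=C(C)C)c(O)c(O)c(OC)c1CC=C(C)C | intermediate
15 | methyl 5-methoxy-3,4-bis(methoxymethoxy)-2,6-bis(3-methylbut-2-en-1-yl)benzoate | COC(=O)c1c(CC=C(C)C)c(OCOC)c(OCOC)c(OC)c1CC=C(C)C | intermediate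
16 | [5-methoxy-3,4-bis(methoxymethoxy)-2,6-bis(3-methylbut-2-en-1-yl)phenyl]methanol | OCc1c(CC=C(C)C)c(OCOC)c(OCOC)c(OC)c1CC=C(C)C | intermediate
17 | [5-methoxy-3,4-bis(methoxymethoxy)-2,6-bis(3-methylbut-2-en-1-yl)phenyl]methyl methanesulfonate | CS(=O)(=O)OCc1c(CC=C(C)C)c(OCOC)c(OCOC)c(OC)c1CC=C(C)C | intermediate (not isolated)
18 | 2-(chloromethyl)-4-methoxy-5,6-bis(methoxymethoxy)-1,3-bis(3-methylbut-2-en-1-yl)benzene | ClCc1c(CC=C(C)C)c(OCOC)c(OCOC)c(OC)c1CC=C(C)C | intermediate
19 | 2,4,6-trihydroxybenzaldehyde | O=Cc1c(O)cc(O)cc1O | starting material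
20 | 2,4,6-tris(methoxymethoxy)benzaldehyde | O=Cc1c(OCOC)cc(OCOC)cc1OCOC | intermediate
21 | {[5-methoxy-3,4-bis(methoxymethoxy)-2,6-bis(3-methylbut-2-en-1-yl)phenyl]methyl}zinc chloride | Cl[Zn]Cc1c(CC=C(C)C)c(OCOC)c(OCOC)c(OC)c1CC=C(C)C | intermediate (not isolated)
22 | 2-[5-methoxy-3,4-bis(methoxymethoxy)-2,6-bis(3-methylbut-2-en-1-yl)phenyl]-1-[2,4,6-tris(methoxymethoxy)phenyl]ethan-1-ol (racemic) | OC(Cc1c(CC=C(C)C)c(OCOC)c(OCOC)c(OC)c1CC=C(C)C)c1c(OCOC)cc(OCOC)cc1OCOC | intermediate
23 | 2-[5-methoxy-3,4-bis(methoxymethoxy)-2,6-bis(3-methylbut-2-en-1-yl)phenyl]-1-[2,4,6-tris(methoxymethoxy)phenyl]ethan-1-one | O=C(Cc1c(CC=C(C)C)c(OCOC)c(OCOC)c(OC)c1CC=C(C)C)c1c(OCOC)cc(OCOC)cc1OCOC | intermediate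
24 | (E)-3-(dimethylamino)-2-[5-methoxy-3,4-bis(methoxymethoxy)-2,6-bis(3-methylbut-2-en-1-yl)phenyl]-1-[2,4,6-tris(methoxymethoxy)phenyl]prop-2-en-1-one | CN(C)/C=C(/C(=O)c1c(OCOC)cc(OCOC)cc1OCOC)c1c(CC=C(C)C)c(OCOC)c(OCOC)c(OC)c1CC=C(C)C | intermediate
25 | erythbigenin, 5,7-dihydroxy-3-[3,4-dihydroxy-5-methoxy-2,6-bis(3-methylbut-2-en-1-yl)phenyl]-4H-chromen-4-one | COc1c(O)c(O)c(CC=C(C)C)c(-c2coc3cc(O)cc(O)c3c2=O)c1CC=C(C)C | target

**Step count**
Total: 16 steps. Longest linear sequence: 14 steps (1–5, 7–11, 13–16) from dimethyl diglycolate; steps 6 and 12 are side branches.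

**Steps most likely to fail**

Step 7. The internal, singly activated ynoate may add too slowly, or the reaction may be diverted to conjugate substitution at the free furan carbon instead of ring closure. The fallback raises the electrophilicity of the dienophile by moving to the aldehyde oxidation level; it sets out from prenyl bromide 7 and furan 9 and returns at benzylic alcohol 16. Copper-catalysed coupling of 7 with propargyl alcohol (CuI, K2CO3, Bu4NBr, DMF) would give 6-methylhept-5-en-2-yn-1-ol F1, and MnO2 in CH2Cl2 would oxidise it to 6-methylhept-5-en-2-ynal F2, whose LUMO lies well below that of the ester and which should add to 9 near room temperature without a Lewis acid. The adduct, the 2-formyl-7-oxanorbornadiene F3, would be opened in the same flask with a trace of ZnI2 to 3-hydroxy-4,5-dimethoxy-2,6-diprenylbenzaldehyde F4. The conditions of steps 8 and 9 applied in the aldehyde series would give 3,4-dihydroxy-5-methoxy-2,6-diprenylbenzaldehyde F5 and then 5-methoxy-3,4-bis(methoxymethoxy)-2,6-diprenylbenzaldehyde F6, and NaBH4 in MeOH would reduce F6 to 16.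

Step 8. The aluminium Lewis acid may trigger cyclisation of the C2' prenyl group onto the neighbouring phenol, or the demethylation may not stop cleanly after one methyl group. The fallback replaces chelation by an SN2 dealkylation with a soft nucleophile; it sets out from phenol 13 and returns at benzylic alcohol 16. MOMCl and i-Pr2NEt would cap O3' to give methyl 4,5-dimethoxy-3-(methoxymethoxy)-2,6-diprenylbenzoate F7. NaSEt in DMF at about 110 °C should then remove the ester methyl group and the O4' methyl group, the ether flanked by two oxygen substituents and para to the carboxyl group, giving 4-hydroxy-5-methoxy-3-(methoxymethoxy)-2,6-diprenylbenzoic acid F8. Excess MOMCl and i-Pr2NEt would convert F8 into methoxymethyl 5-methoxy-3,4-bis(methoxymethoxy)-2,6-diprenylbenzoate F9, which LiAlH4 reduces to 16.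

Step 16. During the five-fold acetal cleavage, protonation of the C2' prenyl alkene followed by ring closure onto the freed O3' hydroxyl (chroman formation) or hydration of a prenyl group may compete. The fallback closes ring C before any free ortho-prenylphenol exists and removes the remaining acetals without protic acid; it sets out from enaminone 24 and ends at 25. MgBr2·OEt2 in CH2Cl2 would cleave, by chelation to the vinylogous amide carbonyl, one of the two equivalent MOM ethers beside it to give the hydroxy enaminone F10. Gentle warming with catalytic pyridinium p-toluenesulfonate would close ring C to the tetra-MOM isoflavone F11 while ring B is still fully protected. The four remaining acetals would then be removed by thiol transacetalisation with ZnBr2 and n-PrSH in CH2Cl2 at 0 °C within minutes to give 25.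

**Further compounds**
F1 | step 7 | 6-methylhept-5-en-2-yn-1-ol | OCC#CCC=C(C)C
F2 | step 7 | 6-methylhept-5-en-2-ynal | O=CC#CCC=C(C)C
F3 | step 7 | 5,6-dimethoxy-1,3-bis(3-methylbut-2-en-1-yl)-7-oxabicyclo[2.2.1]hepta-2,5-diene-2-carbaldehyde (racemic, not isolated) | O=CC1=C(CC=C(C)C)[C@H]2O[C@]1(CC=C(C)C)C(OC)=C2OC
F4 | step 7 | 3-hydroxy-4,5-dimethoxy-2,6-bis(3-methylbut-2-en-1-yl)benzaldehyde | O=Cc1c(CC=C(C)C)c(O)c(OC)c(OC)c1CC=C(C)C
F5 | step 7 | 3,4-dihydroxy-5-methoxy-2,6-bis(3-methylbut-2-en-1-yl)benzaldehyde | O=Cc1c(CC=C(C)C)c(O)c(O)c(OC)c1CC=C(C)C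
F6 | step 7 | 5-methoxy-3,4-bis(methoxymethoxy)-2,6-bis(3-methylbut-2-en-1-yl)benzaldehyde | O=Cc1c(CC=C(C)C)c(OCOC)c(OCOC)c(OC)c1CC=C(C)C
F7 | step 8 | methyl 4,5-dimethoxy-3-(methoxymethoxy)-2,6-bis(3-methylbut-2-en-1-yl)benzoate | COC(=O)c1c(CC=C(C)C)c(OCOC)c(OC)c(OC)c1CC=C(C)C
F8 | step 8 | 4-hydroxy-5-methoxy-3-(methoxymethoxy)-2,6-bis(3-methylbut-2-en-1-yl)benzoic acid | OC(=O)c1c(CC=C(C)C)c(OCOC)c(O)c(OC)c1CC=C(C)C
F9 | step 8 | methoxymethyl 5-methoxy-3,4-bis(methoxymethoxy)-2,6-bis(3-methylbut-2-en-1-yl)benzoate | COCOC(=O)c1c(CC=C(C)C)c(OCOC)c(OCOC)c(OC)c1CC=C(C)C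
F10 | step 16 | (E)-3-(dimethylamino)-1-[2-hydroxy-4,6-bis(methoxymethoxy)phenyl]-2-[5-methoxy-3,4-bis(methoxymethoxy)-2,6-bis(3-methylbut-2-en-1-yl)phenyl]prop-2-en-1-one | CN(C)/C=C(/C(=O)c1c(O)cc(OCOC)cc1OCOC)c1c(CC=C(C)C)c(OCOC)c(OCOC)c(OC)c1CC=C(C)C
F11 | step 16 | 5,7-bis(methoxymethoxy)-3-[5-methoxy-3,4-bis(methoxymethoxy)-2,6-bis(3-methylbut-2-en-1-yl)phenyl]-4H-chromen-4-one | COCOc1cc(OCOC)c2c(c1)occ(-c1c(CC=C(C)C)c(OCOC)c(OCOC)c(OC)c1CC=C(C)C)c2=O
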